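An easy step first: if the same share of free monomer goes each minute, X = ln(free monomer charged / free monomer left) grows in a straight line with time.

| setting | zeta | delta | flask |
|---|---|---|---|
| free monomer | 2.1 M | 2.1 M | 2.1 M |
| transfer agent | 0.10 M | 0.42 M | 0.210 M |
| initiator | 32 mM | 32 mM | 32 mM |
| remark | run made earlier | run made earlier |  |
| time |  |  | 10 min |

| run | time / min | monomer in chains / % | free monomer / % |
|---|---|---|---|
| zeta | 0.833 | 21.8 | 77.2 |
| zeta | 2.00 | 44.6 | 55.3 |
| zeta | 4.00 | 65.4 | 34.6 |
| zeta | 6.00 | 75.9 | 22.7 |
| delta | 0.833 | 20.0 | 78.9 |
| delta | 2.00 | 35.0 | 64.5 |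
| delta | 4.00 | 45.8 | 54.6 |
| delta | 6.00 | 49.0 | 49.6 |

(readings scatter by 0.5 percentage points)

- the average divides the monomer in chains by the number of chains begun, living and dead together
- the earlier runs do not show the number of chains; that part of a forecast is a guess

* average number of monomer units in a chain (chains begun, living or dead) at 10 min
* part of the free monomer that has reacted at 10 min

1. Main step only. I took growth at a steady rate s, so X = s·t. The first zeta reading gave s = 0.311 min⁻¹, so the flask would reach c = 95.5%. But X bent over in the zeta run and the delta run, so I needed the bend.

2. Adding a loss. Suppose the growing centres die away at a rate λ, a pseudo-first-order constant. Then X = (s/λ)(1 − exp(−λt)). X at 4.00 min over X at 2.00 min, less one, equals exp(−λ·2.00 min). That reads λ = 0.117 min⁻¹ for zeta and 0.484 min⁻¹ for delta. Their ratio, 4.14, stands beside an agent ratio of 4.20, so I scaled λ with the agent: 0.244 min⁻¹ for this flask.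

With λ read, X at 2.00 min gave s afresh, averaged over zeta and delta: 0.337 min⁻¹.

The quantity I carried is the reach, A = s/λ, here 1.38: the value X climbs towards. At 10 min this gives c = 71.7%.

3. Going round once more. I had held the agent at its charge. The initiator charge is 15.2% of it. Putting that whole loss back, one agent per initiator, gives c = 76.0%, so I placed my estimate of c between these two values.

4. The runs show no chain count. If each initiator began one chain, dp would be 47.1, which is a guess.

The forecast gave c = 73% (69% to 77%) and dp = 40 (12 to 60), reasoning “Any restarts after transfer add chains, lowering this”.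

The flask gave c = 73.9% and dp = 179. At 10.0 min its living ends and dead chains together came to 0.00853 M against 32 mM of initiator charged, with 0.0117 M of spent initiator beside them. After 100 min the flask held 76.5% monomer in chains, and the reach gives 74.8%.

    living end + transfer agent → dead chain (kL = 0.0180 L mol⁻¹ s⁻¹)
    2 initiator → spent initiator (k = 44.0 L mol⁻¹ s⁻¹)
    free monomer → decomposition product (k = 4.90 × 10⁻⁵ s⁻¹)
    free monomer + initiator → living end + monomer in chains (k = 0.160 L mol⁻¹ s⁻¹)
    free monomer + living end → monomer in chains + living end, rate k5*[living end]*[free monomer] (k = 0.640 L mol⁻¹ s⁻¹)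

For the neighbour flask with 0.13 M of agent, the reach scales to 2.24, which gives c = 82.5% at 10 min. The computed result for that flask is 83.6%.

(Readings and results were computed for substances that don't exist, noise included.)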